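**Plan**

- Feature: ring A (the 3,4,5-trimethoxyphenyl ring) has its O4 oxygen para to the benzylic carbinol C7, and the next carbon, C8, carries the aryl ether oxygen O4' of ring B (the benzoate ring). This C7(OH)–C8–O4' array is what remains when a 4-propenylphenol radical is captured at C8 by a second phenoxyl oxygen and water then adds to the quinone methide at C7.
- Retrosynthesis: C7 carbinol back to the C7 ketone (stereochemistry); then O4-methyl and C5'–H back to a free phenol and a C5'–Br blocking group; then C8–O4' and C7–OH are cut together, giving (E)-2,6-dimethoxy-4-propenylphenol and methyl 5-bromovanillate.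
- Forward: no ring is formed. After allyl-to-propenyl isomerization and bromination of methyl vanillate, the side chain is joined to ring B in one oxidative step, followed by O-methylation, debromination, oxidation at C7 and reduction.
- The bromine on C5' closes the only free ortho carbon of the vanillate, so that its radical can neither dimerize 5–5' nor couple 8–5'.
- Stereochemistry: C7 and C8 arise without control in the coupling. Oxidation erases C7 and leaves C8 epimerizable; the final Ru-catalysed asymmetric transfer hydrogenation with dynamic kinetic resolution sets 7S (catalyst) and 8S (Felkin–Anh-matched enantiomer, threo).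

Key step: step 3

Remark: neolignan locants are used throughout (ring A C1–C6, side chain C7–C8–C9, ring B primed). The target SMILES reads as (7S,8S), which is the threo isomer.

**Route**

Step 1
Reactants: 1 4-allyl-2,6-dimethoxyphenol
Product: 2 (E)-2,6-dimethoxy-4-(prop-1-en-1-yl)phenol
Conditions: RuClH(CO)(PPh3)3 (1 mol %), toluene, 80 °C
Reagents that add atoms: none
Why: Ruthenium hydride-catalysed alkene isomerization (hydrometalation, then β-hydride elimination) moves the double bond into conjugation with ring A and favours the E isomer, as in the eugenol-to-isoeugenol isomerization, and the free phenol is tolerated; any Z isomer is harmless because both geometries give the same quinone methide in step 3.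

Step 2
Reactants: 3 methyl vanillate (methyl 4-hydroxy-3-methoxybenzoate)
Product: 4 methyl 3-bromo-4-hydroxy-5-methoxybenzoate (methyl 5-bromovanillate)
Conditions: Br2 (1.05 equiv), AcOH, rt
Reagents that add atoms: bromine, BrBr
Why: Electrophilic aromatic bromination directed by the phenol to C5, its only free ortho position (the para position carries the ester), as in the bromination of vanillin to 5-bromovanillin; the bromine serves as a removable block of that ring carbon in step 3.

Step 3
Reactants: 2 (E)-2,6-dimethoxy-4-(prop-1-en-1-yl)phenol, 4 methyl 5-bromovanillate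
Product: 6 methyl 3-bromo-4-{[1-hydroxy-1-(4-hydroxy-3,5-dimethoxyphenyl)propan-2-yl]oxy}-5-methoxybenzoate (racemic erythro/threo mixture), via quinone methide 5 (not isolated)
Conditions: Ag2O (1.1 equiv), 4 (3 equiv), 4 Å MS, CH2Cl2, rt, dark, 2 added over 8 h; filter through Celite; then THF–H2O (4:1), TsOH·H2O (5 mol %), rt
Reagents that add atoms: water, O
Why: Ag2O (monovalent silver) removes one electron and one proton from each phenol; the phenoxyl radical of 2 carries spin density on C8, which pairs with the phenoxyl oxygen of the radical of 4 to form the C8–O4' bond and leave the para-quinone methide 5. Once the silver has been filtered off, water adds to the electrophilic C7 of 5 under mild acid catalysis, and the regained aromaticity of ring A drives formation of the C7–OH bond. The closest known reaction type is the dehydrogenative cross-coupling of 4-propenylphenols with a second phenol by Ag2O, peroxidase or laccase, which gives 8-O-4' neolignans and lignin β-aryl ether models. No ring is closed, and C8 and C7 form without control (radical recombination, then water on either face of a planar quinone methide), so 6 should be a racemic erythro/threo mixture that steps 6 and 7 correct. The selectivity needed is cross- over homo-coupling and O- over C-coupling: both ortho positions of each phenol are substituted (OMe/OMe in 2, OMe/Br in 4) and the para carbon of 4 bears the ester, so the radical of 4 has no free ring carbon and should persist, while slow addition keeps the dimerization-prone radical of 2 dilute against an excess of 4. Holding the product as quinone methide 5 (water from the oxidant is taken up by the sieves) until the oxidant is gone keeps the new syringyl-type phenol away from Ag2O and so should prevent chain growth.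

Step 4
Reactants: 6 methyl 3-bromo-4-{[1-hydroxy-1-(4-hydroxy-3,5-dimethoxyphenyl)propan-2-yl]oxy}-5-methoxybenzoate
Product: 7 methyl 3-bromo-4-{[1-hydroxy-1-(3,4,5-trimethoxyphenyl)propan-2-yl]oxy}-5-methoxybenzoate (racemic erythro/threo mixture)
Conditions: MeI (1.5 equiv), K2CO3 (2 equiv), DMF, rt
Reagents that add atoms: iodomethane, CI
Why: Williamson O-methylation, in which carbonate deprotonates only the phenol (the secondary benzylic alcohol is far less acidic) and the hindered 2,6-dimethoxyphenoxide is still alkylated by the small electrophile in DMF, as in the routine methylation of syringyl phenols.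

Step 5
Reactants: 7 methyl 3-bromo-4-{[1-hydroxy-1-(3,4,5-trimethoxyphenyl)propan-2-yl]oxy}-5-methoxybenzoate
Product: 8 methyl 4-{[1-hydroxy-1-(3,4,5-trimethoxyphenyl)propan-2-yl]oxy}-3-methoxybenzoate (racemic erythro/threo mixture)
Conditions: H2 (1 atm), 10% Pd/C, NaOAc (1.5 equiv), MeOH–EtOAc, rt
Reagents that add atoms: none
Why: Heterogeneous palladium-catalysed hydrodebromination (oxidative addition of the aryl C–Br bond to zerovalent palladium, then hydride transfer and reductive elimination) removes the blocking group, while the acetate buffer traps HBr so that the benzylic C7–OH bond, which is cleaved appreciably only under acid, and the non-benzylic C8–O ether stay intact.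

Step 6
Reactants: 8 methyl 4-{[1-hydroxy-1-(3,4,5-trimethoxyphenyl)propan-2-yl]oxy}-3-methoxybenzoate
Product: 9 methyl 3-methoxy-4-{[1-oxo-1-(3,4,5-trimethoxyphenyl)propan-2-yl]oxy}benzoate (racemic)
Conditions: Dess–Martin periodinane (1.3 equiv), CH2Cl2, rt
Reagents that add atoms: none
Why: Dess–Martin oxidation (alkoxide exchange at hypervalent iodine, then α-hydrogen removal) converts the secondary benzylic alcohol into the aryl ketone under neutral conditions that leave the ester and the electron-rich rings alone, and by removing the C7 stereocentre it merges the erythro and threo series into one racemic ketone.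

Step 7
Reactants: 9 methyl 3-methoxy-4-{[1-oxo-1-(3,4,5-trimethoxyphenyl)propan-2-yl]oxy}benzoate
Product: 10 methyl 4-{[(1S,2S)-1-hydroxy-1-(3,4,5-trimethoxyphenyl)propan-2-yl]oxy}-3-methoxybenzoate
Conditions: RuCl(p-cymene)[(R,R)-TsDPEN] (2 mol %), HCO2H–DBU (1:1.1), MeCN, 40 °C
Reagents that add atoms: none
Why: Noyori–Ikariya asymmetric transfer hydrogenation run as a dynamic kinetic resolution, in which DBU interconverts the two C8 enantiomers of 9 through the enolate (C8–H is flanked by the carbonyl and the aryloxy group), the (R,R)-catalyst delivers hydride to the carbonyl face that gives the (R)-1-phenylethanol-type arrangement (7S here, because C8 outranks ring A), and the (8S)-ketone should be consumed faster because it can react through the Felkin–Anh conformer with the C8–OAr bond anti to the incoming hydride, which leads to the threo (7S,8S)-alcohol.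

**Compound list**

1 | 4-allyl-2,6-dimethoxyphenol | C=CCc1cc(OC)c(O)c(OC)c1 | starting material
2 | (E)-2,6-dimethoxy-4-(prop-1-en-1-yl)phenol | C/C=C/c1cc(OC)c(O)c(OC)c1 | intermediate
3 | methyl vanillate (methyl 4-hydroxy-3-methoxybenzoate) | COC(=O)c1ccc(O)c(OC)c1 | starting material
4 | methyl 3-bromo-4-hydroxy-5-methoxybenzoate (methyl 5-bromovanillate) | COC(=O)c1cc(Br)c(O)c(OC)c1 | intermediate
5 | methyl 3-bromo-4-{[1-(3,5-dimethoxy-4-oxocyclohexa-2,5-dien-1-ylidene)propan-2-yl]oxy}-5-methoxybenzoate (racemic para-quinone methide) | COC(=O)c1cc(Br)c(OC(C)C=C2C=C(OC)C(=O)C(OC)=C2)c(OC)c1 | intermediate (not isolated)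
6 | methyl 3-bromo-4-{[1-hydroxy-1-(4-hydroxy-3,5-dimethoxyphenyl)propan-2-yl]oxy}-5-methoxybenzoate (racemic erythro/threo mixture) | COC(=O)c1cc(Br)c(OC(C)C(O)c2cc(OC)c(O)c(OC)c2)c(OC)c1 | intermediate
7 | methyl 3-bromo-4-{[1-hydroxy-1-(3,4,5-trimethoxyphenyl)propan-2-yl]oxy}-5-methoxybenzoate (racemic erythro/threo mixture) | COC(=O)c1cc(Br)c(OC(C)C(O)c2cc(OC)c(OC)c(OC)c2)c(OC)c1 | intermediate
8 | methyl 4-{[1-hydroxy-1-(3,4,5-trimethoxyphenyl)propan-2-yl]oxy}-3-methoxybenzoate (racemic erythro/threo mixture) | COC(=O)c1ccc(OC(C)C(O)c2cc(OC)c(OC)c(OC)c2)c(OC)c1 | intermediate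
9 | methyl 3-methoxy-4-{[1-oxo-1-(3,4,5-trimethoxyphenyl)propan-2-yl]oxy}benzoate (racemic) | COC(=O)c1ccc(OC(C)C(=O)c2cc(OC)c(OC)c(OC)c2)c(OC)c1 | intermediate
10 | methyl 4-{[(1S,2S)-1-hydroxy-1-(3,4,5-trimethoxyphenyl)propan-2-yl]oxy}-3-methoxybenzoate, (7S,8S), threo | COC(=O)c1ccc(O[C@@H](C)[C@@H](O)c2cc(OC)c(OC)c(OC)c2)c(OC)c1 | target

**Step count**

Total steps: 7. Longest linear sequence: 6 steps (steps 2–7 from methyl vanillate 3; equally step 1 followed by steps 3–7 from 1).

**Steps most likely to fail**

Step 3 (key step). The electron-poor phenol 4 may be oxidized too slowly by Ag2O to supply its radical, so that self-coupling and chain growth of the propenylphenol radical outrun the cross-coupling. In that case the C8–O4' bond would be made by substitution instead of radical pairing. Purchased 1-(3,4,5-trimethoxyphenyl)propan-1-one F1 is brominated at the α-carbon with CuBr2 in refluxing EtOAc–CHCl3 to give 2-bromo-1-(3,4,5-trimethoxyphenyl)propan-1-one F2. Methyl vanillate 3 is then alkylated with F2 (K2CO3, acetone, reflux) in a Williamson ether synthesis that gives the racemic ketone directly. This fallback sets out from 3 and rejoins the route at 9, so that steps 2 to 6 are not needed.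

Step 7. Epimerization at C8 may lag behind hydride transfer, or the Felkin–Anh discrimination between the two ketone enantiomers may be weak, so that reduction of the mismatched enantiomer erodes the threo selectivity. The fallback sets out from 9 and replaces the dynamic resolution by a reagent-controlled reduction with recycling. Corey–Bakshi–Shibata reduction ((S)-2-methyl-CBS-oxazaborolidine 10 mol %, BH3·SMe2, THF, −20 °C) should set 7S on both C8 enantiomers and give 10 together with its C8 epimer, methyl 4-{[(1S,2R)-1-hydroxy-1-(3,4,5-trimethoxyphenyl)propan-2-yl]oxy}-3-methoxybenzoate F3. The two diastereomers are separated by chromatography, which returns the sequence to the route at 10. F3 is oxidized again under the conditions of step 6, and the resulting ketone is racemized at C8 with DBU and fed back as 9.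

Step 5. Hydrogenolysis may spread from the C–Br bond to the benzylic C7–O bond, or the debromination may stall on a poisoned catalyst surface. The fallback sets out from 7 and changes the order, so that no benzylic C–O single bond is present when the bromine leaves. Dess–Martin oxidation of 7 (CH2Cl2, rt) gives methyl 3-bromo-5-methoxy-4-{[1-oxo-1-(3,4,5-trimethoxyphenyl)propan-2-yl]oxy}benzoate F4. Homogeneous formate reduction of the aryl bromide (Pd(OAc)2, PPh3, HCO2Na, DMF, 80 °C), which does not touch an aryl ketone, then rejoins the route at 9.

Further compounds
F1 | step 3 | 1-(3,4,5-trimethoxyphenyl)propan-1-one (purchased) | CCC(=O)c1cc(OC)c(OC)c(OC)c1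
F2 | step 3 | 2-bromo-1-(3,4,5-trimethoxyphenyl)propan-1-one (racemic) | CC(Br)C(=O)c1cc(OC)c(OC)c(OC)c1
F3 | step 7 | methyl 4-{[(1S,2R)-1-hydroxy-1-(3,4,5-trimethoxyphenyl)propan-2-yl]oxy}-3-methoxybenzoate, (7S,8R), erythro | COC(=O)c1ccc(O[C@H](C)[C@@H](O)c2cc(OC)c(OC)c(OC)c2)c(OC)c1
F4 | step 5 | methyl 3-bromo-5-methoxy-4-{[1-oxo-1-(3,4,5-trimethoxyphenyl)propan-2-yl]oxy}benzoate (racemic) | COC(=O)c1cc(Br)c(OC(C)C(=O)c2cc(OC)c(OC)c(OC)c2)c(OC)c1
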